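(The constants used here stand for no real mixture, and the outcome is calculated.)

The leftover worth watching in this flask is the target still dissolved, the stock that substrate can attack to form side product, while crystals draw the rest out of solution.

substrate 0.23 M; gas phase 51 mM (held); time 4.0 min

- the target and crystals together standing at 4.0 min, as a percentage of the substrate charged
- concentration of dissolved gas in solution at 4.0 min, in percent of saturation

- percentages count the substrate that a species holds: one side product counts as two
- target is meant together with its crystals
- solid, in amounts per volume of the solution: crystals
- at the start none of the gas is dissolved
- run time (flask): 4.0 min

My ledger follows the substrate, the limiting reagent. Gas enters at 15 s⁻¹, faster than the starting demand of 0.529 s⁻¹, so dissolved gas stays near 51 mM. Substrate therefore falls pseudo-first-order through the gas step, with a lifetime of about 8.53 s by that step, and the run lasts 28.2 such lifetimes, so the ledger closes over the whole charge. Crystals respond within 1.00 s, quicker than that lifetime, so dissolved target tracks its making. I drop the solubility of 2.9 mM, which is smaller than the level of about 27.0 mM that making against crystallising gives at the start. Each mole of substrate consumed then leaves standing a fraction of target: the dissolution coefficient over itself plus two times the side-step rate constant times the substrate present. Integrating over the charge needs one number, the crowding number, two times the side-step rate constant times the charged substrate over the dissolution coefficient, here 0.506. Target and crystals then stand at the natural logarithm of one plus that number, divided by the number: 80.9%. The remaining 19.1% closes the books as side product. The run is far longer than the lifetime, so my reckoning puts dissolved gas at 51 mM by the end.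

The forecast gives 78% and 100%, lower on the first than my figure, on the ground that “that excess feeds the side reaction”.

The simulation gives 78.7% and 100%.

    crystals ⇌ target, rate k1*(cs1 - [target]) while solid is left; crystals form when [target] > cs1 (cs1 = 2.9 mM, k1 = 1.0 s⁻¹)
    substrate + dissolved gas → target (k2 = 2.3 L mol⁻¹ s⁻¹)
    gas phase ⇌ dissolved gas, rate k3*(csat - [dissolved gas]) (k3 = 15 s⁻¹, csat = 51 mM)
    substrate + target → side product (k4 = 1.1 L mol⁻¹ s⁻¹)

In this flask the low solubility of target is the main reason for the yield: crystals put target beyond the reach of substrate, and target and crystals stand at 78.7% with it against 35.4% without it. The crowding number weighs that escape against the attack, and the yield reckoned from it lies 2.2 percentage points above the simulated one in this flask. For the neighbour flask with 0.39 M of substrate the number rises to 0.858, which gives 72.2%, and that flask reads 70.7%.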